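**Plan**

- Cuts: the CH2–CH2 link between decalin C2 and the dioxane (made as an alkene by Julia–Kocienski olefination, then reduced with diimide); ring B at C1–C8a and C4–C4a; the two C–O bonds of the dioxane O–O unit.
- Enabling feature: ring B (C1, C2, C3, C4, C4a, C8a) has a tetrasubstituted C2=C3 alkene with a carbon substituent on C2, the gem-dimethyl carbon C1 bonded to C8a, and C4 bonded to C4a. This is a 2-oxy diene C1=C2(O)–C3=C4 laid across C8a–C4a of a cyclohexenone whose carbonyl carbon is C5. Because C1 carries two methyl groups the diene cannot adopt the s-cis geometry, so the two bonds are made one after the other through enolates.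
- Forward order: ring A comes from an anisole as a 5-silylcyclohexenone; ring B closes in step 6; the C5 ketone and C7 silyl group become the C5=C6(Me) alkene and the C2 enol triflate becomes CH2SO2PT; the 1,2-dioxane is closed separately (epoxide perhydrolysis, then peroxide SN2) and joined last.
- Stereochemistry: C8a by addition anti to the C7 silyl group of the resolved (S)-enone, C4a by the cis ring closure; the dioxane quaternary carbon from (S)-2-methylglycidol (inverted on perhydrolysis); the dioxane CH carbon and the α-methyl carbon from a (Z)-crotylboration (CH carbon inverted in the ring closure).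

Key step: step 6

Assumption: cinchonine is taken to select the (S)-enone in the thiol addition of step 3 (crystalline adduct of the 3R,5R series); if the sense proves opposite, its pseudo-enantiomer cinchonidine is used instead.

Target: (2R)-2-[(3R,6R)-6-methyl-6-{2-[(4aR,8aS)-1,1,3,6-tetramethyl-1,4,4a,7,8,8a-hexahydronaphthalen-2-yl]ethyl}-1,2-dioxan-3-yl]propanoic acid, cis-fused.

**Part A – silyl enone and vinyl ketone**

Step 1
Reactants: 1 (3-methoxyphenyl)trimethylsilane
Product: 2 1-methoxy-3-(trimethylsilyl)cyclohexa-1,4-diene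
Conditions: Li, NH3(l), THF, t-BuOH, −78 → −33 °C; NH4Cl
Reagents that add atoms: none
Why: Birch reduction; the methoxy-bearing carbon stays sp2 and the silyl-bearing carbon is protonated, both substituent effects pointing to the same 1,4-diene.

Step 2
Reactants: 2 1-methoxy-3-(trimethylsilyl)cyclohexa-1,4-diene
Product: 4 rac-5-(trimethylsilyl)cyclohex-2-en-1-one, via β,γ-enone 3 (not isolated)
Conditions: (CO2H)2, MeOH/H2O, rt; then DBU (cat.), CH2Cl2, rt
Reagents that add atoms: water, O
Why: Mild acid hydrolysis of the enol ether should give the β,γ-enone without protodesilylating the allylic silane, and base-mediated conjugation through the dienolate then moves the alkene away from silicon.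

Step 3
Reactants: 4 rac-5-(trimethylsilyl)cyclohex-2-en-1-one
Product: 5 (3R,5R)-3-[(4-methylphenyl)sulfanyl]-5-(trimethylsilyl)cyclohexan-1-one
Conditions: 4-MeC6H4SH (0.6 equiv), cinchonine (5 mol%), toluene, rt; recrystallisation
Reagents that add atoms: 4-methylbenzenethiol, Cc1ccc(S)cc1
Why: Cinchona-alkaloid-catalysed thia-Michael addition acts as a kinetic resolution, the thiol adding trans to the silyl group, and recrystallisation of the adduct should bring it to enantiopurity.

Step 4
Reactants: 5 (3R,5R)-3-[(4-methylphenyl)sulfanyl]-5-(trimethylsilyl)cyclohexan-1-one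
Product: 7 (S)-5-(trimethylsilyl)cyclohex-2-en-1-one, via sulfoxide 6 (not isolated)
Conditions: mCPBA (1.0 equiv), CH2Cl2, −78 °C; then DBU, rt
Reagents that add atoms: none
Why: Sulfide oxidation followed by E1cB elimination of the β-sulfinyl ketone regenerates the enone without touching the silyl-bearing stereocentre.

Step 5
Reactants: 8 isobutyryl chloride; 9 isopropenylmagnesium bromide
Product: 10 2,4-dimethylpent-1-en-3-one
Conditions: Fe(acac)3 (3 mol%), THF, −78 °C; cold aq. HCl
Reagents that add atoms: none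
Why: Iron-catalysed acylation of a Grignard reagent by an acid chloride is fast at −78 °C and stops at the ketone.

**Part B – ring B and the decalin sulfone**

Step 6
Reactants: 7 (S)-5-(trimethylsilyl)cyclohex-2-en-1-one; 10 2,4-dimethylpent-1-en-3-one
Product: 14 (4aS,7S,8aS)-1,1,3-trimethyl-5-oxo-7-(trimethylsilyl)-1,4,4a,5,6,7,8,8a-octahydronaphthalen-2-yl trifluoromethanesulfonate, via lithium dienolate 11 (not isolated), via monocyclic Michael-adduct enolate 12 (not isolated), via bicyclic C2 lithium enolate 13 (not isolated)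
Conditions: LDA (1.05 equiv), THF, −78 °C, then 10; then 7, −78 → −20 °C; then N-(5-chloro-2-pyridyl)triflimide, −78 → 0 °C; aq. NH4Cl
Reagents that add atoms: N-(5-chloropyridin-2-yl)-1,1,1-trifluoro-N-[(trifluoromethyl)sulfonyl]methanesulfonamide, FC(F)(F)S(=O)(=O)N(c1ccc(Cl)cn1)S(=O)(=O)C(F)(F)F
Why: Kinetic deprotonation of 10 at the isopropyl methine gives the cross-conjugated dienolate 11, whose fully substituted carbon adds to C3 of 7 (forming C1–C8a); the ring enolate 12 then attacks the CH2 terminus of the tethered isopropenyl ketone (forming C4–C4a), and the resulting C2 enolate 13 is O-sulfonylated before it can equilibrate. The closest known reaction type is the Michael–Michael ring closure of enone α′-enolates with cyclic enones (anionic formal [4+2]) combined with trapping of the final enolate as an enol triflate. Ring B closes by a 6-endo-trig (enolexo) conjugate addition. C8a is set by axial attack on the enone face anti to the C7 trimethylsilyl group, as in other conjugate additions to 5-silylcyclohexenones, and C4a by the ring closure itself, because axial C-alkylation of enolate 12 with the tether pseudo-equatorial on C8a can only deliver the cis ring fusion. The step needs 1,4- over 1,2-addition and no proton transfer from the C6 methylene to enolate 13: the hindered nucleophile makes carbonyl addition reversible, the intramolecular second addition drains the first equilibrium, and low temperature with immediate triflation should preserve the C2=C3 enolate regiochemistry.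

Step 7
Reactants: 14 the C2 enol triflate
Product: 15 methyl (4aS,7S,8aS)-1,1,3-trimethyl-5-oxo-7-(trimethylsilyl)-1,4,4a,5,6,7,8,8a-octahydronaphthalene-2-carboxylate
Conditions: Pd(OAc)2 (5 mol%), dppp, CO (1 atm), MeOH, Et3N, DMF, 70 °C
Reagents that add atoms: carbon monoxide, [C-]#[O+]; methanol, CO
Why: Palladium-catalysed methoxycarbonylation of an enol triflate, well established for 2,6,6-trisubstituted cyclohexenyl triflates of the cyclogeranate type; no stereocentre is touched.

Step 8
Reactants: 15 the silyl keto ester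
Product: 17 methyl (4aS,8aS)-1,1,3-trimethyl-5-oxo-1,4,4a,5,8,8a-hexahydronaphthalene-2-carboxylate, via 6-bromo ketone 16 (not isolated)
Conditions: LDA, THF, −78 °C; NBS, −78 °C; then TBAF, THF, 0 °C; aq. NH4Cl
Reagents that add atoms: none
Why: Kinetic deprotonation at the C6 methylene (not the C4a methine) and enolate bromination place bromine next to the silyl-bearing C7, and fluoride-induced desilylbromination then gives the C6=C7 enone regiospecifically under non-equilibrating conditions that leave C4a alone.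

Step 9
Reactants: 17 the enone ester
Product: 18 methyl (4aS,8aS)-6-iodo-1,1,3-trimethyl-5-oxo-1,4,4a,5,8,8a-hexahydronaphthalene-2-carboxylate
Conditions: I2, pyridine, CH2Cl2, 0 °C → rt
Reagents that add atoms: iodine, II
Why: α-Iodination of a cyclic enone by iodine/pyridine (addition–elimination through the pyridinium enolate) functionalises C6 only.

Step 10
Reactants: 18 the α-iodoenone
Product: 19 methyl (4aS,8aS)-1,1,3,6-tetramethyl-5-oxo-1,4,4a,5,8,8a-hexahydronaphthalene-2-carboxylate
Conditions: MeZnCl, Pd2(dba)3 (2.5 mol%), P(2-furyl)3 (10 mol%), THF/DMF, rt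
Reagents that add atoms: methylzinc chloride, C[Zn]Cl
Why: Negishi cross-coupling of an α-iodoenone with a methylzinc reagent installs the C6 methyl group under neutral conditions that do not enolise toward C4a.

Step 11
Reactants: 19 the α-methyl enone
Product: 21 methyl (4aS,8aS)-1,1,3,6-tetramethyl-5-{[(trifluoromethyl)sulfonyl]oxy}-1,4,4a,7,8,8a-hexahydronaphthalene-2-carboxylate, via C5 lithium enolate 20 (not isolated)
Conditions: L-Selectride, THF, −78 °C; then N-(5-chloro-2-pyridyl)triflimide, −78 → 0 °C; aq. NH4Cl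
Reagents that add atoms: N-(5-chloropyridin-2-yl)-1,1,1-trifluoro-N-[(trifluoromethyl)sulfonyl]methanesulfonamide, FC(F)(F)S(=O)(=O)N(c1ccc(Cl)cn1)S(=O)(=O)C(F)(F)F
Why: 1,4-Hydride delivery to the β-unsubstituted C7 of the α-methyl enone gives the C5–C6 enolate regiospecifically, and O-triflation fixes the position of the future C5=C6 alkene.

Step 12
Reactants: 21 the C5 enol triflate
Product: 22 methyl (4aR,8aS)-1,1,3,6-tetramethyl-1,4,4a,7,8,8a-hexahydronaphthalene-2-carboxylate
Conditions: Pd(OAc)2, PPh3, HCO2H, n-Bu3N, DMF, 60 °C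
Reagents that add atoms: none
Why: Palladium-catalysed formate reduction of the enol triflate replaces OTf by H, leaving the trisubstituted C5=C6 alkene and the cis ring fusion untouched.

Step 13
Reactants: 22 the diene ester
Product: 23 [(4aR,8aS)-1,1,3,6-tetramethyl-1,4,4a,7,8,8a-hexahydronaphthalen-2-yl]methanol
Conditions: DIBAL-H, CH2Cl2, −78 → 0 °C; Rochelle salt
Reagents that add atoms: none
Why: DIBAL-H 1,2-reduction of the hindered conjugated ester gives the allylic alcohol.

Step 14
Reactants: 23 the allylic alcohol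
Product: 24 5-({[(4aR,8aS)-1,1,3,6-tetramethyl-1,4,4a,7,8,8a-hexahydronaphthalen-2-yl]methyl}sulfanyl)-1-phenyl-1H-tetrazole
Conditions: 1-phenyl-1H-tetrazole-5-thiol, PPh3, DIAD, THF, 0 °C → rt
Reagents that add atoms: 1-phenyl-1H-tetrazole-5-thiol, Sc1nnnn1-c1ccccc1
Why: Mitsunobu thioetherification of the primary allylic alcohol with the acidic tetrazole thiol.

Step 15
Reactants: 24 the PT sulfide
Product: 25 5-({[(4aR,8aS)-1,1,3,6-tetramethyl-1,4,4a,7,8,8a-hexahydronaphthalen-2-yl]methyl}sulfonyl)-1-phenyl-1H-tetrazole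
Conditions: (NH4)6Mo7O24·4H2O (10 mol%), 30% H2O2, EtOH, 0 °C → rt
Reagents that add atoms: hydrogen peroxide, OO
Why: Molybdate-catalysed peroxide oxidation should take the sulfide to the sulfone faster than it epoxidises the hindered ring alkenes.

**Part C – formyl-dioxane ester**

Step 16
Reactants: 26 (S)-2-methylglycidol
Product: 27 [(2R)-2-methyloxiran-2-yl]methyl 4-methylbenzenesulfonate
Conditions: TsCl, Et3N, DMAP (cat.), CH2Cl2, 0 °C
Reagents that add atoms: 4-methylbenzenesulfonyl chloride, Cc1ccc(cc1)S(Cl)(=O)=O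
Why: Sulfonylation of the primary alcohol; the quaternary stereocentre is not involved (its descriptor changes only through CIP priorities).

Step 17
Reactants: 27 the glycidyl tosylate; 28 allylmagnesium bromide
Product: 30 (2R)-2-(but-3-en-1-yl)-2-methyloxirane, via tosyloxy alcohol 29 (not isolated)
Conditions: CuI (10 mol%), THF, −40 → −20 °C; aq. NH4Cl; then K2CO3, MeOH, rt
Reagents that add atoms: none
Why: Copper-catalysed Grignard opening of the epoxide at its CH2 terminus, then closure of the tertiary alkoxide onto the tosylate, carries the intact quaternary C–O bond into the new epoxide.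

Step 18
Reactants: 30 the butenyl epoxide
Product: 31 3-[(2R)-2-methyloxiran-2-yl]propanal
Conditions: O3, CH2Cl2, −78 °C; Me2S, −78 °C → rt
Reagents that add atoms: ozone, [O-][O+]=O
Why: Ozonolysis of the terminal alkene with reductive work-up; the 2,2-disubstituted epoxide is inert to ozone.

Step 19
Reactants: 31 the epoxy aldehyde
Product: 32 (3S,4S)-3-methyl-6-[(2R)-2-methyloxiran-2-yl]hex-1-en-4-ol
Conditions: (Z)-crotyl-B(Ipc)2 of the (−)-α-pinene series [from cis-but-2-ene, n-BuLi, KOt-Bu, (+)-Ipc2BOMe, BF3·OEt2], THF, −78 °C; then NaBO3·4H2O, THF/H2O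
Reagents that add atoms: (Z)-crotyldiisopinocampheylborane, C/C=C\CB([C@H]1C[C@H]2C[C@@H]([C@@H]1C)C2(C)C)[C@H]1C[C@H]2C[C@@H]([C@@H]1C)C2(C)C
Why: Reagent-controlled (Z)-crotylboration through a closed chair transition state: the Z geometry gives the syn (3S,4S) relationship and the isopinocampheyl ligands of this series direct attack to the Re face, the boron trifluoride used to free the borane being consumed before the epoxy aldehyde is added.

Step 20
Reactants: 32 the homoallylic alcohol
Product: 33 (3S,4S)-3-methyl-6-[(2R)-2-methyloxiran-2-yl]hex-1-en-4-yl methanesulfonate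
Conditions: MsCl, Et3N, CH2Cl2, 0 °C
Reagents that add atoms: methanesulfonyl chloride, CS(Cl)(=O)=O
Why: Mesylation of the secondary alcohol with retention prepares C4 for displacement.

Step 21
Reactants: 33 the epoxy mesylate
Product: 34 (3S,4S,7S)-7-hydroperoxy-8-hydroxy-3,7-dimethyloct-1-en-4-yl methanesulfonate
Conditions: anhydrous H2O2 in Et2O, phosphomolybdic acid (cat.), rt
Reagents that add atoms: hydrogen peroxide, OO
Why: Phosphomolybdic-acid-catalysed perhydrolysis opens the 2,2-disubstituted epoxide at its tertiary carbon with inversion, giving the tertiary hydroperoxide and the primary alcohol, while mesylate and terminal alkene are inert to neutral ethereal hydrogen peroxide.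

Step 22
Reactants: 34 the hydroperoxy mesylate
Product: 35 [(3S,6R)-6-[(2S)-but-3-en-2-yl]-3-methyl-1,2-dioxan-3-yl]methanol
Conditions: KOt-Bu (1.0 equiv), 18-crown-6, THF, 0 °C
Reagents that add atoms: none
Why: Intramolecular peroxide alkylation (6-exo-tet SN2 of the hydroperoxide anion on the mesylate) closes the 1,2-dioxane with inversion at the CH carbon, one equivalent of base deprotonating only the far more acidic OOH.

Step 23
Reactants: 35 the vinyl dioxane
Product: 37 (2R)-2-[(3R,6S)-6-(hydroxymethyl)-6-methyl-1,2-dioxan-3-yl]propanoic acid, via peroxy aldehyde 36 (not isolated)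
Conditions: O3, CH2Cl2, −78 °C; Me2S; then NaClO2, NaH2PO4, 2-methylbut-2-ene, t-BuOH/H2O, 0 °C
Reagents that add atoms: ozone, [O-][O+]=O; sodium chlorite, [Na+].[O-]Cl=O
Why: Ozonolysis then Pinnick oxidation convert the vinyl group into the carboxylic acid without isolating the epimerisable β-peroxy aldehyde, the dialkyl peroxide and the primary alcohol being inert to both oxidants.

Step 24
Reactants: 37 the hydroxy acid
Product: 38 methyl (2R)-2-[(3R,6S)-6-(hydroxymethyl)-6-methyl-1,2-dioxan-3-yl]propanoate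
Conditions: TMSCHN2, MeOH/toluene, 0 °C
Reagents that add atoms: trimethylsilyldiazomethane, C[Si](C)(C)C=[N+]=[N-]
Why: Esterification with trimethylsilyldiazomethane under neutral conditions avoids base at the β-peroxy α-stereocentre.

Step 25
Reactants: 38 the hydroxy ester
Product: 39 methyl (2R)-2-[(3R,6S)-6-formyl-6-methyl-1,2-dioxan-3-yl]propanoate
Conditions: Dess–Martin periodinane, NaHCO3, CH2Cl2, 0 °C → rt
Reagents that add atoms: none
Why: Dess–Martin oxidation of the neopentyl-type primary alcohol gives the non-enolisable aldehyde under buffered conditions.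

**Part D – coupling and completion**

Step 26
Reactants: 25 the decalin PT sulfone; 39 the formyl-dioxane ester
Product: 40 methyl (2R)-2-[(3R,6S)-6-methyl-6-{(E)-2-[(4aR,8aS)-1,1,3,6-tetramethyl-1,4,4a,7,8,8a-hexahydronaphthalen-2-yl]ethenyl}-1,2-dioxan-3-yl]propanoate
Conditions: KHMDS (1.0 equiv), THF, −78 °C; then 39, −78 °C → rt; aq. NH4Cl
Reagents that add atoms: none
Why: Julia–Kocienski olefination: the allylic sulfonyl anion adds to the non-enolisable aldehyde and Smiles rearrangement with loss of SO2 gives the diene, whose E/Z ratio is irrelevant because the new alkene is reduced next; exactly one equivalent of base is used to avoid β-elimination at the peroxy ester.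

Step 27
Reactants: 40 the diene ester
Product: 41 methyl (2R)-2-[(3R,6R)-6-methyl-6-{2-[(4aR,8aS)-1,1,3,6-tetramethyl-1,4,4a,7,8,8a-hexahydronaphthalen-2-yl]ethyl}-1,2-dioxan-3-yl]propanoate
Conditions: KO2CN=NCO2K, AcOH, MeOH/CH2Cl2, 0 °C → rt (portionwise)
Reagents that add atoms: none
Why: Diimide should reduce the disubstituted alkene much faster than the tri- and tetrasubstituted ring alkenes and does not cleave the O–O bond.

Step 28
Reactants: 41 the methyl ester
Product: 42 (2R)-2-[(3R,6R)-6-methyl-6-{2-[(4aR,8aS)-1,1,3,6-tetramethyl-1,4,4a,7,8,8a-hexahydronaphthalen-2-yl]ethyl}-1,2-dioxan-3-yl]propanoic acid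
Conditions: LiOH·H2O, THF/MeOH/H2O, 0 °C → rt; then 1 M HCl to pH 3
Reagents that add atoms: lithium hydroxide, [Li+].[OH-]
Why: Saponification of the methyl ester at low temperature, as used for related 1,2-dioxane propanoates, followed by mild acidification; cold, short exposure is meant to prevent retro-oxa-Michael opening at the α-centre.

**Compound list**

1 | (3-methoxyphenyl)trimethylsilane | COc1cccc([Si](C)(C)C)c1 | starting material
2 | 1-methoxy-3-(trimethylsilyl)cyclohexa-1,4-diene | COC1=CC([Si](C)(C)C)C=CC1 | intermediate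
3 | rac-5-(trimethylsilyl)cyclohex-3-en-1-one | O=C1CC=CC([Si](C)(C)C)C1 | intermediate (not isolated)
4 | rac-5-(trimethylsilyl)cyclohex-2-en-1-one | O=C1C=CCC([Si](C)(C)C)C1 | intermediate
5 | (3R,5R)-3-[(4-methylphenyl)sulfanyl]-5-(trimethylsilyl)cyclohexan-1-one | C1C(=O)C[C@@H](Sc2ccc(C)cc2)C[C@@H]1[Si](C)(C)C | intermediate
6 | (3R,5R)-3-(4-methylbenzenesulfinyl)-5-(trimethylsilyl)cyclohexan-1-one (sulfur epimers) | C1C(=O)C[C@@H](S(=O)c2ccc(C)cc2)C[C@@H]1[Si](C)(C)C | intermediate (not isolated)
7 | (S)-5-(trimethylsilyl)cyclohex-2-en-1-one | C1C(=O)C=CC[C@@H]1[Si](C)(C)C | intermediate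
8 | isobutyryl chloride | CC(C)C(Cl)=O | starting material
9 | isopropenylmagnesium bromide | CC(=C)[Mg]Br | starting material
10 | 2,4-dimethylpent-1-en-3-one | CC(C)C(=O)C(C)=C | intermediate
11 | lithium 2,4-dimethylpenta-1,3-dien-3-olate | [Li]OC(=C(C)C)C(C)=C | intermediate (not isolated)
12 | lithium (3S,5S)-3-(2,4-dimethyl-3-oxopent-4-en-2-yl)-5-(trimethylsilyl)cyclohex-1-en-1-olate | C1C(O[Li])=C[C@@H](C(C)(C)C(=O)C(C)=C)C[C@@H]1[Si](C)(C)C | intermediate (not isolated)
13 | lithium (4aS,7S,8aS)-1,1,3-trimethyl-5-oxo-7-(trimethylsilyl)-1,4,4a,5,6,7,8,8a-octahydronaphthalen-2-olate | C1C(=O)[C@H]2CC(C)=C(O[Li])C(C)(C)[C@H]2C[C@@H]1[Si](C)(C)C | intermediate (not isolated)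
14 | (4aS,7S,8aS)-1,1,3-trimethyl-5-oxo-7-(trimethylsilyl)-1,4,4a,5,6,7,8,8a-octahydronaphthalen-2-yl trifluoromethanesulfonate (cis-fused) | C1C(=O)[C@H]2CC(C)=C(OS(=O)(=O)C(F)(F)F)C(C)(C)[C@H]2C[C@@H]1[Si](C)(C)C | intermediate
15 | methyl (4aS,7S,8aS)-1,1,3-trimethyl-5-oxo-7-(trimethylsilyl)-1,4,4a,5,6,7,8,8a-octahydronaphthalene-2-carboxylate | C1C(=O)[C@H]2CC(C)=C(C(=O)OC)C(C)(C)[C@H]2C[C@@H]1[Si](C)(C)C | intermediate
16 | methyl (4aS,7S,8aS)-6-bromo-1,1,3-trimethyl-5-oxo-7-(trimethylsilyl)-1,4,4a,5,6,7,8,8a-octahydronaphthalene-2-carboxylate (C6 configuration not defined) | BrC1C(=O)[C@H]2CC(C)=C(C(=O)OC)C(C)(C)[C@H]2C[C@@H]1[Si](C)(C)C | intermediate (not isolated)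
17 | methyl (4aS,8aS)-1,1,3-trimethyl-5-oxo-1,4,4a,5,8,8a-hexahydronaphthalene-2-carboxylate | C1=CC(=O)[C@H]2CC(C)=C(C(=O)OC)C(C)(C)[C@H]2C1 | intermediate
18 | methyl (4aS,8aS)-6-iodo-1,1,3-trimethyl-5-oxo-1,4,4a,5,8,8a-hexahydronaphthalene-2-carboxylate | C1=C(I)C(=O)[C@H]2CC(C)=C(C(=O)OC)C(C)(C)[C@H]2C1 | intermediate
19 | methyl (4aS,8aS)-1,1,3,6-tetramethyl-5-oxo-1,4,4a,5,8,8a-hexahydronaphthalene-2-carboxylate | C1=C(C)C(=O)[C@H]2CC(C)=C(C(=O)OC)C(C)(C)[C@H]2C1 | intermediate
20 | C5 lithium enolate (C5(OLi)=C6) formed by 1,4-reduction of 19 | C1C(C)=C(O[Li])[C@H]2CC(C)=C(C(=O)OC)C(C)(C)[C@H]2C1 | intermediate (not isolated)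
21 | methyl (4aS,8aS)-1,1,3,6-tetramethyl-5-{[(trifluoromethyl)sulfonyl]oxy}-1,4,4a,7,8,8a-hexahydronaphthalene-2-carboxylate | C1C(C)=C(OS(=O)(=O)C(F)(F)F)[C@H]2CC(C)=C(C(=O)OC)C(C)(C)[C@H]2C1 | intermediate
22 | methyl (4aR,8aS)-1,1,3,6-tetramethyl-1,4,4a,7,8,8a-hexahydronaphthalene-2-carboxylate | CC1=C[C@H]2CC(C)=C(C(=O)OC)C(C)(C)[C@H]2CC1 | intermediate
23 | [(4aR,8aS)-1,1,3,6-tetramethyl-1,4,4a,7,8,8a-hexahydronaphthalen-2-yl]methanol | CC1=C[C@H]2CC(C)=C(CO)C(C)(C)[C@H]2CC1 | intermediate
24 | 5-({[(4aR,8aS)-1,1,3,6-tetramethyl-1,4,4a,7,8,8a-hexahydronaphthalen-2-yl]methyl}sulfanyl)-1-phenyl-1H-tetrazole | CC1=C[C@H]2CC(C)=C(CSc3nnnn3-c3ccccc3)C(C)(C)[C@H]2CC1 | intermediate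
25 | 5-({[(4aR,8aS)-1,1,3,6-tetramethyl-1,4,4a,7,8,8a-hexahydronaphthalen-2-yl]methyl}sulfonyl)-1-phenyl-1H-tetrazole | CC1=C[C@H]2CC(C)=C(CS(=O)(=O)c3nnnn3-c3ccccc3)C(C)(C)[C@H]2CC1 | intermediate
26 | (S)-2-methylglycidol, [(2S)-2-methyloxiran-2-yl]methanol | OC[C@@]1(C)CO1 | starting material
27 | [(2R)-2-methyloxiran-2-yl]methyl 4-methylbenzenesulfonate | Cc1ccc(cc1)S(=O)(=O)OC[C@@]1(C)CO1 | intermediate
28 | allylmagnesium bromide | C=CC[Mg]Br | starting material
29 | (2R)-2-hydroxy-2-methylhex-5-en-1-yl 4-methylbenzenesulfonate | Cc1ccc(cc1)S(=O)(=O)OC[C@@](O)(C)CCC=C | intermediate (not isolated)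
30 | (2R)-2-(but-3-en-1-yl)-2-methyloxirane | C1O[C@]1(C)CCC=C | intermediate
31 | 3-[(2R)-2-methyloxiran-2-yl]propanal | C1O[C@]1(C)CCC=O | intermediate
32 | (3S,4S)-3-methyl-6-[(2R)-2-methyloxiran-2-yl]hex-1-en-4-ol | C1O[C@]1(C)CC[C@H](O)[C@@H](C)C=C | intermediate
33 | (3S,4S)-3-methyl-6-[(2R)-2-methyloxiran-2-yl]hex-1-en-4-yl methanesulfonate | C1O[C@]1(C)CC[C@H](OS(C)(=O)=O)[C@@H](C)C=C | intermediate
34 | (3S,4S,7S)-7-hydroperoxy-8-hydroxy-3,7-dimethyloct-1-en-4-yl methanesulfonate | OC[C@](OO)(C)CC[C@H](OS(C)(=O)=O)[C@@H](C)C=C | intermediate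
35 | [(3S,6R)-6-[(2S)-but-3-en-2-yl]-3-methyl-1,2-dioxan-3-yl]methanol | OC[C@]1(C)CC[C@H]([C@@H](C)C=C)OO1 | intermediate
36 | (2R)-2-[(3R,6S)-6-(hydroxymethyl)-6-methyl-1,2-dioxan-3-yl]propanal | OC[C@]1(C)CC[C@H]([C@@H](C)C=O)OO1 | intermediate (not isolated)
37 | (2R)-2-[(3R,6S)-6-(hydroxymethyl)-6-methyl-1,2-dioxan-3-yl]propanoic acid | OC[C@]1(C)CC[C@H]([C@@H](C)C(=O)O)OO1 | intermediate
38 | methyl (2R)-2-[(3R,6S)-6-(hydroxymethyl)-6-methyl-1,2-dioxan-3-yl]propanoate | OC[C@]1(C)CC[C@H]([C@@H](C)C(=O)OC)OO1 | intermediate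
39 | methyl (2R)-2-[(3R,6S)-6-formyl-6-methyl-1,2-dioxan-3-yl]propanoate | O=C[C@]1(C)CC[C@H]([C@@H](C)C(=O)OC)OO1 | intermediate
40 | methyl (2R)-2-[(3R,6S)-6-methyl-6-{(E)-2-[(4aR,8aS)-1,1,3,6-tetramethyl-1,4,4a,7,8,8a-hexahydronaphthalen-2-yl]ethenyl}-1,2-dioxan-3-yl]propanoate | CC1=C[C@H]2CC(C)=C(/C=C/[C@]3(C)CC[C@H]([C@@H](C)C(=O)OC)OO3)C(C)(C)[C@H]2CC1 | intermediate
41 | methyl (2R)-2-[(3R,6R)-6-methyl-6-{2-[(4aR,8aS)-1,1,3,6-tetramethyl-1,4,4a,7,8,8a-hexahydronaphthalen-2-yl]ethyl}-1,2-dioxan-3-yl]propanoate | CC1=C[C@H]2CC(C)=C(CC[C@]3(C)CC[C@H]([C@@H](C)C(=O)OC)OO3)C(C)(C)[C@H]2CC1 | intermediate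
42 | (2R)-2-[(3R,6R)-6-methyl-6-{2-[(4aR,8aS)-1,1,3,6-tetramethyl-1,4,4a,7,8,8a-hexahydronaphthalen-2-yl]ethyl}-1,2-dioxan-3-yl]propanoic acid | CC1=C[C@H]2CC(C)=C(CC[C@]3(C)CC[C@H]([C@@H](C)C(=O)O)OO3)C(C)(C)[C@H]2CC1 | target

**Totals and risks**

Total step count: 28. Longest linear sequence: 17 steps (steps 1–4, 6–15, 26–28).

Steps most likely to fail:

1. Step 6. The fully substituted enolate carbon may add slowly, so that 1,2-addition to the enone carbonyl, proton transfer from the enone or from the C6 methylene to the enolates, or scrambling of the C2 enolate before triflation can take over. The fallback sets out from 10 (with 7) and returns at 14, and avoids any free enolate. Ketone 10 is converted with TBSOTf/Et3N into the silyl dienol ether tert-butyl[(2,4-dimethylpenta-1,3-dien-3-yl)oxy]dimethylsilane F1. F1 and 7 are combined under triflimide (Tf2NH) catalysis in CH2Cl2 at −78 °C; this silyl-transfer double Mukaiyama–Michael sequence forms the same C1–C8a and C4–C4a bonds with the same facial control and should give the bicyclic silyl enol ether (4aS,7S,8aS)-2-{[tert-butyl(dimethyl)silyl]oxy}-1,1,3-trimethyl-7-(trimethylsilyl)-4,4a,6,7,8,8a-hexahydronaphthalen-5(1H)-one F2. CsF and PhNTf2 in DME then exchange silyl for triflyl to give 14.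

2. Step 22. SN2 attack at the β-branched secondary carbon may be slow, allowing E2 loss of the mesylate, base-induced fragmentation of the β-hydroxy hydroperoxide, or ether formation by the primary hydroxyl. The fallback sets out from 31 and returns at 38, closing the ring by conjugate addition instead of displacement. Wittig reaction of 31 with methyl 2-(triphenylphosphoranylidene)propanoate gives the enoate methyl (2E)-2-methyl-5-[(2R)-2-methyloxiran-2-yl]pent-2-enoate F3. Perhydrolysis as in step 21 gives the hydroperoxide methyl (2E,6S)-6-hydroperoxy-7-hydroxy-2,6-dimethylhept-2-enoate F4. Et2NH in CF3CH2OH then induces 6-exo-trig oxa-Michael closure to the dioxane ester; the quaternary centre is already fixed, and 38 would be separated by chromatography from its diastereomers at the ring CH and α-carbons. This path is shorter but not stereocontrolled at those two centres.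

3. Step 26. Addition of the hindered allylic sulfonyl anion to the α-quaternary α-peroxy aldehyde may be slow, allowing self-condensation of the sulfone or base-induced β-elimination in the peroxy ester. The fallback sets out from 23 and returns at 40, replacing the sulfone anion by a phosphorus ylide. Alcohol 23 with Ph3P·HBr in MeOH gives the phosphonium salt {[(4aR,8aS)-1,1,3,6-tetramethyl-1,4,4a,7,8,8a-hexahydronaphthalen-2-yl]methyl}triphenylphosphonium bromide F5. Ylide formation with NaHMDS at −78 °C and addition of 39 gives 40 by Wittig olefination, the alkene geometry again being irrelevant.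

**Further compounds**

F1 | step 6 | tert-butyl[(2,4-dimethylpenta-1,3-dien-3-yl)oxy]dimethylsilane | CC(C)=C(O[Si](C)(C)C(C)(C)C)C(C)=C
F2 | step 6 | (4aS,7S,8aS)-2-{[tert-butyl(dimethyl)silyl]oxy}-1,1,3-trimethyl-7-(trimethylsilyl)-4,4a,6,7,8,8a-hexahydronaphthalen-5(1H)-one | C1C(=O)[C@H]2CC(C)=C(O[Si](C)(C)C(C)(C)C)C(C)(C)[C@H]2C[C@@H]1[Si](C)(C)C
F3 | step 22 | methyl (2E)-2-methyl-5-[(2R)-2-methyloxiran-2-yl]pent-2-enoate | C1O[C@]1(C)CC/C=C(\C)C(=O)OC
F4 | step 22 | methyl (2E,6S)-6-hydroperoxy-7-hydroxy-2,6-dimethylhept-2-enoate | OC[C@](OO)(C)CC/C=C(\C)C(=O)OC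
F5 | step 26 | {[(4aR,8aS)-1,1,3,6-tetramethyl-1,4,4a,7,8,8a-hexahydronaphthalen-2-yl]methyl}triphenylphosphonium bromide | CC1=C[C@H]2CC(C)=C(C[P+](c3ccccc3)(c3ccccc3)c3ccccc3)C(C)(C)[C@H]2CC1.[Br-]
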